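Per second, the summer run reads as losing a steady fraction of its starting material. Between 40.0 s and 80.0 s this pseudo-first-order constant reads κ = 0.00224 s⁻¹. Traced back to the full charge, the same line starts at a lag τ = 9.94 s.

the same everywhere: gas 200 mM (held)

|  | starting material | remark | time |
|---|---|---|---|
| midnight | 3 M | the very flask that is asked about, followed so far |  |
| summer | 2 M | run made earlier |  |
| flask | 3.0 M |  | 2.0 min |

| run | time / s | mono adduct / % | starting material / % |
|---|---|---|---|
| midnight | 10.0 | 1.8 | 98.9 |
| midnight | 12.0 | 1.3 | 99.6 |
| midnight | 20.0 | 1.6 | 97.7 |
| midnight | 25.0 | 0 | 96.5 |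
| summer | 15.0 | 0 | 99.9 |
| summer | 30.0 | 2.1 | 95.5 |
| summer | 40.0 | 4.4 | 93.5 |
| summer | 60.0 | 4.8 | 89.7 |
| summer | 80.0 | 8.4 | 85.5 |

(standard deviation of a reading: 1 percentage point)

- the earlier runs were read with a standard deviation of 1 percentage point
- at the start none of the gas is in solution
- coupling partner is what gas becomes in solution

1. amount of mono adduct at 2.0 min, in percent of the starting material charged
2. concentration of coupling partner in solution at 2.0 min, in percent of saturation

The givens fold into one number, the loss number N, the count of κ-lifetimes that have passed from the lag to the time t:

N = κ(t − τ) = 0.246, so starting material left = exp(−N) = 78.2%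

The test is the midnight run, at a different charge from the summer run. At 25.0 s, N predicts a loss of 3.32%, and the reading is 3.50%, with a scatter of 1 percentage point.

One number is still not enough. In the summer readings, mono adduct reads as f = 55.0% of the loss, so this reckoning gives for the mono adduct y:

y = f(1 − exp(−N)) = 12.0%

N gives no saturation, so this reckoning offers no value for it.

The forecast says y = 11% (8% to 14%) and saturation 78% (58% to 97%), holding that “the gas sits somewhat below saturation”. The y of 12.0% from N stands higher than the forecast's.

The flask gives y = 11.3% and saturation 45.5%, which is 32 points below the forecast. In this flask at 2.00 min, coupling partner is made 1.01 times as fast as it is used up. Starting material in this flask stands at 81%, against 78.2% from N.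

    starting material + coupling partner → mono adduct (k = 0.0130 M⁻¹ s⁻¹)
    gas ⇌ coupling partner, rate k2*(csat - [coupling partner]) (kL = 0.0510 s⁻¹)
    starting material + coupling partner → other mono adduct (k = 0.00850 M⁻¹ s⁻¹)
    coupling partner + other mono adduct → bis adduct (k = 0.0370 M⁻¹ s⁻¹)
    coupling partner + mono adduct → bis adduct (k = 0.00510 M⁻¹ s⁻¹)

In the flask left until 3.0 min, N = 0.380, which gives 68.4% starting material and y = 17.4%. That flask holds 72% starting material and 16.4% mono adduct.

The numbers in the tables were generated by integration on assumed constants, and the scatter is random.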